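The readings come from a simulation for substances that don't exist; scatter was added.

If this flask behaves like the east and west runs, D climbs early, falls back and comes to rest, and the level where it rests can be reckoned before the flask is started.

| setting | east | west | flask |
|---|---|---|---|
| E | 0.10 M | 0.10 M | 0.10 M |
| J | 0.070 M | 0.070 M | 0.0700 M |
| X | 8.3 mM | 8.3 mM | 8.3 mM |
| Q | 0.14 mM | 0.22 mM | 0.10 mM |
| remark | run made earlier | run made earlier |  |
| time |  |  | 40 min |

| run | time / min | D / % | Z / % |
|---|---|---|---|
| east | 0.417 | 49.8 | 19.6 |
| east | 0.833 | 44.0 | 37.0 |
| east | 2.00 | 31.0 | 56.4 |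
| east | 4.00 | 24.6 | 65.8 |
| east | 8.00 | 22.1 | 69.4 |
| east | 20.0 | 22.2 | 70.0 |
| east | 40.0 | 22.5 | 69.9 |
| west | 0.417 | 44.5 | 26.5 |
| west | 0.833 | 37.9 | 45.8 |
| west | 2.00 | 27.6 | 62.4 |
| west | 4.00 | 23.2 | 68.1 |
| west | 8.00 | 22.5 | 69.6 |
| west | 20.0 | 21.9 | 69.7 |
| west | 40.0 | 22.0 | 69.8 |

(scatter of a reading: 0.3 percentage points)



* the best time, 40 min at the latest, for D
* the amount of D, in percent of the E charged, at that time
* the first time at which D reaches 38%, in the same percent, in min

J is charged at 0.0700 M against 0.10 M of E, so J is the limiting reagent, and if each J carries one E to Z, the charges leave a pool of 30.0% of the E outside Z. The readings reach the same pool a second way: at 40.0 min, Z leaves 30.1% in the east run and 30.2% in the west run. Charges and readings are different things, and they agree within the scatter of 0.3 percentage points, so the pool can be trusted.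

That pool is divided between D and E. D takes 0.748 of it in the east run and 0.728 in the west run, a gap of the size that scatter makes on a pool of this size. Their mean, 0.738, is the resting share, the part of the pool standing as D once the readings stop moving. The west run makes Z faster at first, 26.5% against 19.6% at 0.417 min, yet it ends level with the east run. My own reckoning for the flask, whose charge of Q is smaller than in either run, is therefore a resting D of 22.1%, provided that charge still brings the flask to rest within 40 min.

The forecast puts the best at 53.5% (range 50.5% to 57%) at 0.46 min (0.33 min to 0.62 min), and the first passage of the level at 0.15 min (0.1 min to 0.22 min). It warns: “The peak is also extrapolated, since no reading is that early”.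

The flask gives its best, 53.7% of D, at 0.450 min, and D first reaches the level at 0.143 min.

    E + X ⇌ X + D (K = 2.80, k = 8.40 M⁻¹ s⁻¹)
    J + Q + D → Q + Z (k = 2500 M⁻² s⁻¹)

At that best time E still holds 29.4%. The resting share on the pool gave 22.1%, and the flask stands at 22.1% of D at 40.0 min. A neighbouring flask with 0.018 M of J has a pool of 82.0%, on which the share gives 60.5%, and that flask ends with 60.4% of D.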